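## Retrosynthetic overview

- **Feature:** in the furan ring, the C2=C3 bond joins two carbons of different character. C2 is bonded to O1 and the 4-hydroxyphenyl ring, so it is at the carboxyl oxidation level. C3 lies between C3a and the aroyl C=O, so it is the carbon of a keto-stabilised carbanion. This pairs an aryl ester with an acyl ylide.
- **Disconnections, backwards:** the six O–CH3 bonds, then the C7–C(=O) bond of the dihydrochalcone chain (Friedel–Crafts on the phloroglucinol-type benzo ring), then C2=C3 (intramolecular Wittig olefination of the ester).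
- **Wittig precursor:** it is cut at O1–C(=O) (4-methoxybenzoyl chloride), at C3–C(=O) (2,4-dimethoxybenzoyl chloride) and at C3–P (PPh3·HBr on the benzylic alcohol from 2-hydroxy-4,6-dimethoxybenzaldehyde).
- **Order of acylations:** C3 is acylated while O1 is silylated, and the ester goes on last. A non-stabilised ylide next to an aryl ester would close early to the 3-unsubstituted benzofuran, or pass its acyl group from O to C.
- **Rings:** all four benzene rings are bought. The furan is the only ring formed, in the key step.

Key step: step 6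

Remark: the target has no stereocentre and no stable axis of chirality, so it is one achiral compound and no step needs stereocontrol.
Remark: the counter-ion of 4 may be partly exchanged for chloride in step 3; this does not affect step 4, and 4 is written as the bromide.

## Route

Step 1
Reactants: 1 2-hydroxy-4,6-dimethoxybenzaldehyde
Product: 2 2-(hydroxymethyl)-3,5-dimethoxyphenol
Conditions: NaBH4, THF/MeOH, 0 °C; aq NH4Cl quench; crude product used at once
Reagents that add atoms: none
Why: Borohydride 1,2-reduction of the aldehyde, run cold and quenched near neutral pH so that the electron-rich o-hydroxybenzyl alcohol does not ionise to its o-quinone methide.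

Step 2
Reactants: 2 2-(hydroxymethyl)-3,5-dimethoxyphenol
Product: 3 (2-hydroxy-4,6-dimethoxybenzyl)triphenylphosphonium bromide
Conditions: PPh3·HBr (1.05 equiv), MeCN, reflux
Reagents that add atoms: triphenylphosphine hydrobromide, Br.c1ccc(cc1)P(c1ccccc1)c1ccccc1
Why: SN1-type substitution in which HBr ionises the trioxygenated benzylic alcohol and PPh3 traps the cation, the standard preparation of o-hydroxybenzyl phosphonium salts.

Step 3
Reactants: 3 (2-hydroxy-4,6-dimethoxybenzyl)triphenylphosphonium bromide
Product: 4 [2-(tert-butyldimethylsilyloxy)-4,6-dimethoxybenzyl]triphenylphosphonium bromide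
Conditions: TBSCl (1.3 equiv), imidazole (2.5 equiv), CH2Cl2, rt
Reagents that add atoms: tert-butyldimethylsilyl chloride, CC(C)(C)[Si](C)(C)Cl
Why: Imidazole-promoted silylation of the phenol gives a mask with no electrophilic carbonyl, so the reactive ylide of step 4 has nothing to close onto, and aryl TBS ethers are known to survive benzylic ylide generation.

Step 4
Reactants: 4 [2-(tert-butyldimethylsilyloxy)-4,6-dimethoxybenzyl]triphenylphosphonium bromide; 5 2,4-dimethoxybenzoyl chloride
Product: 8 2-[2-(tert-butyldimethylsilyloxy)-4,6-dimethoxyphenyl]-1-(2,4-dimethoxyphenyl)-2-(triphenylphosphoranylidene)ethan-1-one, via benzylic ylide 6 (not isolated), via acylphosphonium chloride 7 (not isolated)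
Conditions: LiHMDS (2.1 equiv), THF, −78 → 0 °C; 5 (1.0 equiv) added slowly, −78 °C → rt
Reagents that add atoms: none
Why: C-acylation of a semi-stabilised phosphonium ylide by an aroyl chloride, in which the second equivalent of the hindered amide base removes the acidic proton of 7, so no ylide is lost by proton exchange and the bench-stable keto ylide results.

Step 5
Reactants: 8 2-[2-(tert-butyldimethylsilyloxy)-4,6-dimethoxyphenyl]-1-(2,4-dimethoxyphenyl)-2-(triphenylphosphoranylidene)ethan-1-one; 9 4-methoxybenzoyl chloride
Product: 11 2-[2-(2,4-dimethoxyphenyl)-2-oxo-1-(triphenylphosphoranylidene)ethyl]-3,5-dimethoxyphenyl 4-methoxybenzoate, via ammonium phenoxide 10 (not isolated)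
Conditions: TBAF (1.0 M in THF, 1.05 equiv), 4 Å MS, THF, 0 °C, 15 min; then 9 (1.3 equiv), 0 °C → rt
Reagents that add atoms: none
Why: Fluoride desilylation frees a phenoxide far more nucleophilic than the delocalised keto ylide, and trapping it at once by O-acylation (Schotten–Baumann type) puts the 4-methoxybenzoyl group on O1 only and stops the phenoxide from adding to the neighbouring ketone, while the stabilised ylide does not olefinate at this temperature.

Step 6
Reactants: 11 2-[2-(2,4-dimethoxyphenyl)-2-oxo-1-(triphenylphosphoranylidene)ethyl]-3,5-dimethoxyphenyl 4-methoxybenzoate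
Product: 13 (2,4-dimethoxyphenyl)[4,6-dimethoxy-2-(4-methoxyphenyl)-1-benzofuran-3-yl]methanone, via oxaphosphetane 12 (not isolated)
Conditions: dry PhMe (0.03 M), N2, 110 °C (o-xylene, 140 °C, if slow)
Reagents that add atoms: none
Why: On heating, the ylide carbon (future C3) adds to the carbonyl carbon of the aryl 4-methoxybenzoate (future C2), the adduct closes to oxaphosphetane 12, and cycloreversion expels Ph3P=O to leave the C2=C3 double bond of the aromatic furan. The closest known reaction type is the intramolecular Wittig olefination of o-acyloxybenzyl phosphonium ylides, which is documented also for C-acylated (keto-stabilised) ylides that give 3-aroyl-2-arylbenzofurans in hot toluene. The furan ring (O1–C2–C3–C3a–C7a) closes in the 5-exo-trig mode, since the attacked C=O is exocyclic to the new ring. The two stereocentres of 12 are transient (cis fusion is forced by the four-membered ring) and vanish with Ph3P=O, so nothing has to be controlled. The ylide must choose the ester carbonyl over its own ketone and each aryl group must keep its place: the ketone could react only through a strained four-membered P–O ring that leads to an alkyne under pyrolysis far above 110 °C, and the placement is fixed because 4-methoxybenzoyl sits on O1 and 2,4-dimethoxybenzoyl on C3 before any heat is applied. The two ortho substituents twist the benzo ring out of the P=C–C=O plane, which holds the ester carbonyl over the carbanion lobe, and aromatisation together with P=O bond formation supplies the driving force.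

Step 7
Reactants: 14 3-(4-methoxyphenyl)propanoic acid
Product: 15 3-(4-methoxyphenyl)propanoyl chloride
Conditions: (COCl)2 (1.3 equiv), DMF (cat.), CH2Cl2, 0 °C → rt; concentrate
Reagents that add atoms: oxalyl chloride, O=C(Cl)C(=O)Cl
Why: DMF-catalysed (Vilsmeier-type) activation converts the acid into its chloride under cold, mild conditions that leave the anisole ring untouched.

Step 8
Reactants: 13 (2,4-dimethoxyphenyl)[4,6-dimethoxy-2-(4-methoxyphenyl)-1-benzofuran-3-yl]methanone; 15 3-(4-methoxyphenyl)propanoyl chloride
Product: 16 1-[3-(2,4-dimethoxybenzoyl)-4,6-dimethoxy-2-(4-methoxyphenyl)-1-benzofuran-7-yl]-3-(4-methoxyphenyl)propan-1-one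
Conditions: 15 (1.3 equiv), SnCl4 (2.5 equiv), CH2Cl2, 0 °C → rt
Reagents that add atoms: none
Why: Friedel–Crafts acylation in which the three oxygen donors of the benzo ring direct to C5 and C7, of which C7 (flanked by one OMe and the substituent-free O1) is less hindered and is the site where 2,3-disubstituted 4,6-dimethoxybenzofurans are known to be formylated and acylated, while SnCl4 bound to the C3 ketone deactivates the 2,4-dimethoxybenzoyl ring and the anisyl rings carry only one donor.

Step 9
Reactants: 16 1-[3-(2,4-dimethoxybenzoyl)-4,6-dimethoxy-2-(4-methoxyphenyl)-1-benzofuran-7-yl]-3-(4-methoxyphenyl)propan-1-one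
Product: 17 1-[3-(2,4-dihydroxybenzoyl)-4,6-dihydroxy-2-(4-hydroxyphenyl)-1-benzofuran-7-yl]-3-(4-hydroxyphenyl)propan-1-one (CNP0181782.0)
Conditions: BBr3 (12 equiv), CH2Cl2, −78 °C → rt; ice-water quench
Reagents that add atoms: none
Why: BBr3 aryl methyl ether cleavage (boron complexation at each OMe, then SN2 attack of bromide on methyl) removes all six methyl groups, chelation helping those close to a carbonyl, while the ketones, the furan and the CH2CH2 link are inert and the cold aqueous quench frees the six phenols.

## Compound list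

| No. | Name | SMILES | Role |
|---|---|---|---|
| 1 | 2-hydroxy-4,6-dimethoxybenzaldehyde | COc1cc(O)c(C=O)c(OC)c1 | starting material |
| 2 | 2-(hydroxymethyl)-3,5-dimethoxyphenol | COc1cc(O)c(CO)c(OC)c1 | intermediate |
| 3 | (2-hydroxy-4,6-dimethoxybenzyl)triphenylphosphonium bromide | [Br-].COc1cc(O)c(C[P+](c2ccccc2)(c2ccccc2)c2ccccc2)c(OC)c1 | intermediate |
| 4 | [2-(tert-butyldimethylsilyloxy)-4,6-dimethoxybenzyl]triphenylphosphonium bromide | [Br-].COc1cc(O[Si](C)(C)C(C)(C)C)c(C[P+](c2ccccc2)(c2ccccc2)c2ccccc2)c(OC)c1 | intermediate |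
| 5 | 2,4-dimethoxybenzoyl chloride | COc1ccc(C(=O)Cl)c(OC)c1 | starting material |
| 6 | [2-(tert-butyldimethylsilyloxy)-4,6-dimethoxybenzylidene]triphenylphosphorane | COc1cc(O[Si](C)(C)C(C)(C)C)c(C=P(c2ccccc2)(c2ccccc2)c2ccccc2)c(OC)c1 | intermediate |
| 7 | {1-[2-(tert-butyldimethylsilyloxy)-4,6-dimethoxyphenyl]-2-(2,4-dimethoxyphenyl)-2-oxoethyl}triphenylphosphonium chloride (racemic, transient) | [Cl-].COc1ccc(C(=O)C(c2c(OC)cc(OC)cc2O[Si](C)(C)C(C)(C)C)[P+](c2ccccc2)(c2ccccc2)c2ccccc2)c(OC)c1 | intermediate |
| 8 | 2-[2-(tert-butyldimethylsilyloxy)-4,6-dimethoxyphenyl]-1-(2,4-dimethoxyphenyl)-2-(triphenylphosphoranylidene)ethan-1-one | COc1ccc(C(=O)C(c2c(OC)cc(OC)cc2O[Si](C)(C)C(C)(C)C)=P(c2ccccc2)(c2ccccc2)c2ccccc2)c(OC)c1 | intermediate |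
| 9 | 4-methoxybenzoyl chloride | COc1ccc(C(=O)Cl)cc1 | starting material |
| 10 | tetrabutylammonium 2-[2-(2,4-dimethoxyphenyl)-2-oxo-1-(triphenylphosphoranylidene)ethyl]-3,5-dimethoxyphenolate | CCCC[N+](CCCC)(CCCC)CCCC.COc1ccc(C(=O)C(c2c(OC)cc(OC)cc2[O-])=P(c2ccccc2)(c2ccccc2)c2ccccc2)c(OC)c1 | intermediate |
| 11 | 2-[2-(2,4-dimethoxyphenyl)-2-oxo-1-(triphenylphosphoranylidene)ethyl]-3,5-dimethoxyphenyl 4-methoxybenzoate (key-step precursor) | COc1ccc(cc1)C(=O)Oc1cc(OC)cc(OC)c1C(=P(c1ccccc1)(c1ccccc1)c1ccccc1)C(=O)c1ccc(OC)cc1OC | intermediate |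
| 12 | 1,2-oxaphosphetane cis-fused to the 2,3-dihydrobenzofuran at C2–C3 (P on C3, O on C2; racemic, one enantiomer drawn) | COc1ccc(cc1)[C@]12Oc3cc(OC)cc(OC)c3[C@@]1(C(=O)c1ccc(OC)cc1OC)P(c1ccccc1)(c1ccccc1)(c1ccccc1)O2 | intermediate |
| 13 | (2,4-dimethoxyphenyl)[4,6-dimethoxy-2-(4-methoxyphenyl)-1-benzofuran-3-yl]methanone (key-step product) | COc1ccc(cc1)-c1oc2cc(OC)cc(OC)c2c1C(=O)c1ccc(OC)cc1OC | intermediate |
| 14 | 3-(4-methoxyphenyl)propanoic acid | COc1ccc(CCC(=O)O)cc1 | starting material |
| 15 | 3-(4-methoxyphenyl)propanoyl chloride | COc1ccc(CCC(=O)Cl)cc1 | intermediate |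
| 16 | 1-[3-(2,4-dimethoxybenzoyl)-4,6-dimethoxy-2-(4-methoxyphenyl)-1-benzofuran-7-yl]-3-(4-methoxyphenyl)propan-1-one | O=C(CCc1ccc(OC)cc1)c1c(OC)cc(OC)c2c(C(=O)c3ccc(OC)cc3OC)c(-c3ccc(OC)cc3)oc12 | intermediate |
| 17 | 1-[3-(2,4-dihydroxybenzoyl)-4,6-dihydroxy-2-(4-hydroxyphenyl)-1-benzofuran-7-yl]-3-(4-hydroxyphenyl)propan-1-one | O=C(CCc1ccc(O)cc1)c1c(O)cc(O)c2c(C(=O)c3ccc(O)cc3O)c(-c3ccc(O)cc3)oc12 | target |

**Total step count:** 9.
**Longest linear sequence:** 8 (steps 1–6, 8, 9, from compound 1); step 7 is a one-step side branch.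

## Steps most likely to fail

**Step 6.** The doubly stabilised, fully substituted ylide carbon may add too slowly to the donor-deactivated ester carbonyl. The tetrahedral adduct may also open by loss of the phenoxide before Ph3P=O leaves, which would let the two aroyl groups change places.
- The fallback builds the furan without phosphorus. It sets out from 1 and comes back at 13.
- Acid-catalysed reaction of 1 with ethyl diazoacetate (HBF4·OEt2 cat., CH2Cl2, then conc. H2SO4) proceeds by homologation with a 1,2-aryl shift, then cyclodehydration. It should give ethyl 4,6-dimethoxy-1-benzofuran-3-carboxylate F1, in which C3 already carries its carbonyl carbon.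
- MeNH(OMe)·HCl/i-PrMgCl (THF, −20 °C) should convert F1 into N,4,6-trimethoxy-N-methyl-1-benzofuran-3-carboxamide F2.
- 2,4-Dimethoxyphenylmagnesium bromide (THF, 0 °C, Weinreb ketone synthesis) should then give (2,4-dimethoxyphenyl)(4,6-dimethoxy-1-benzofuran-3-yl)methanone F3.
- Pd-catalysed C2–H arylation with 4-bromoanisole (Pd(OAc)2, PCy3·HBF4, PivOH, K2CO3, DMA, 100 °C) works by concerted metalation–deprotonation at the acidic C2–H next to O1 and should deliver 13.

**Step 4.** Two ortho substituents shield the ylide carbon and slow C–C bond formation. The amide base may then consume the acid chloride, or proton exchange between the ylide and the acylphosphonium salt may stall the conversion.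
- The fallback drops the silyl mask and carries the flatter ester through the C-acylation. It sets out from 3 and comes back at 13, with 11 passed through in the flask.
- Selective O-acylation of 3 with 9 (1.0 equiv, Et3N 1.0 equiv, CH2Cl2, 0 °C) should give [2-(4-methoxybenzoyloxy)-4,6-dimethoxybenzyl]triphenylphosphonium bromide F4.
- F4 is then treated with an excess of 5 and Et3N in toluene, rt → 110 °C. The ylide forms only in low stationary concentration in the presence of much acid chloride, is C-acylated to 11, and closes in the same pot.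
- Early ring closure of the non-acylated ylide is the loss channel of this variant. That is why it serves only as a reserve.

**Step 8.** Site selectivity may erode through attack at C5 or on the dimethoxybenzoyl ring. The acid chloride may acylate its own anisole ring, and the Lewis acid may cleave methyl ethers next to the carbonyl groups.
- The fallback brings in C7 as a one-carbon unit with a weak, highly selective electrophile and adds the chain as a nucleophile. It sets out from 13 and comes back at 16.
- Vilsmeier–Haack formylation (POCl3, DMF, 0 → 60 °C) should give 3-(2,4-dimethoxybenzoyl)-4,6-dimethoxy-2-(4-methoxyphenyl)-1-benzofuran-7-carbaldehyde F5.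
- 2-(4-Methoxyphenyl)ethylmagnesium bromide (THF, −78 °C) should add to the aldehyde in preference to the hindered, donor-deactivated diaryl ketone. The product is (2,4-dimethoxyphenyl){7-[1-hydroxy-3-(4-methoxyphenyl)propyl]-4,6-dimethoxy-2-(4-methoxyphenyl)-1-benzofuran-3-yl}methanone F6, which is racemic.
- Dess–Martin oxidation removes that stereocentre and gives 16.

## Further compounds

F1 | step 6 | ethyl 4,6-dimethoxy-1-benzofuran-3-carboxylate | CCOC(=O)c1coc2cc(OC)cc(OC)c12
F2 | step 6 | N,4,6-trimethoxy-N-methyl-1-benzofuran-3-carboxamide | CON(C)C(=O)c1coc2cc(OC)cc(OC)c12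
F3 | step 6 | (2,4-dimethoxyphenyl)(4,6-dimethoxy-1-benzofuran-3-yl)methanone | COc1ccc(C(=O)c2coc3cc(OC)cc(OC)c23)c(OC)c1
F4 | step 4 | [2-(4-methoxybenzoyloxy)-4,6-dimethoxybenzyl]triphenylphosphonium bromide | [Br-].COc1ccc(cc1)C(=O)Oc1cc(OC)cc(OC)c1C[P+](c1ccccc1)(c1ccccc1)c1ccccc1
F5 | step 8 | 3-(2,4-dimethoxybenzoyl)-4,6-dimethoxy-2-(4-methoxyphenyl)-1-benzofuran-7-carbaldehyde | O=Cc1c(OC)cc(OC)c2c(C(=O)c3ccc(OC)cc3OC)c(-c3ccc(OC)cc3)oc12
F6 | step 8 | (2,4-dimethoxyphenyl){7-[1-hydroxy-3-(4-methoxyphenyl)propyl]-4,6-dimethoxy-2-(4-methoxyphenyl)-1-benzofuran-3-yl}methanone (racemic) | OC(CCc1ccc(OC)cc1)c1c(OC)cc(OC)c2c(C(=O)c3ccc(OC)cc3OC)c(-c3ccc(OC)cc3)oc12
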